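Target forms in a closed flask from substrate and partner, and the flasks asked about differ in partner charge and nothing else.

| flask | substrate | partner | temperature | remark | time |
|---|---|---|---|---|---|
| north | 1 M | 0.62 equiv | 5 °C | run made earlier |  |
| north-east | 1 M | 2.4 equiv | 20 °C | run made earlier |  |
| maple | 1.0 M | 1.30 equiv | 20 °C |  | 6.0 h |
| cedar | 1.0 M | 0.500 equiv | 20 °C |  | 6.0 h |
| elm | 1.0 M | 1.00 equiv | 20 °C |  | 6.0 h |
| birch | 1.0 M | 2.00 equiv | 20 °C |  | 6.0 h |

| run | time / h | target / % |
|---|---|---|
| north | 1.00 | 0 |
| north | 2.00 | 0.3 |
| north | 5.00 | 0.9 |
| north | 12.0 | 5.9 |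
| north-east | 0.500 | 0.6 |
| north-east | 1.00 | 4.6 |
| north-east | 2.50 | 25.1 |
| north-east | 6.00 | 58.5 |

(scatter of a reading: 0.3 percentage points)

* all flasks from highest to lowest amount of target, in percent of the substrate charged, at 6.0 h (maple / cedar / elm / birch)
* the amount of target, in percent of the substrate charged of the flask you put first, at 6.0 h
* the amount of target, in percent of the substrate charged of the flask you put last, at 6.0 h



The north run, at 5 °C, stands at a different temperature from the asked flasks, so the reckoning here starts from the north-east run. That run looks contradictory. It holds 2.4 equiv of partner, a large charge. Yet target gains 20 percentage points in the 1.50 h after 1.00 h and 33 points in the 3.50 h after 2.50 h, which is a slower pace.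

The two can be put together by supposing that a large partner charge stops paying in proportion, with the yield bending towards the substrate charged. The rule adopted here, an assumption, is that, at 6.0 h and 20 °C with the substrate charge held, the ratio of target to the rest of the substrate charged (what is not found as target) is proportional to partner charge. The north-east reading then gives K = 1.70, the equal-share charge: the partner charge at which target equals the rest of the substrate. Target is then charge/(charge + K), which rises with partner and gives 54.0% for birch and 22.7% for cedar.

The forecast gives birch > maple > elm > cedar, with 51% for birch and 15% for cedar, and adds: “The lag may lengthen at low partner, or the partner order may exceed one, so cedar could come in lower.” The equal-share rule gives the same order but puts cedar higher.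

The flasks give birch > maple > elm > cedar, with 56.0% in birch and 25.3% in cedar.

    substrate ⇌ intermediate A (K = 16.0, k = 0.942 h⁻¹, Ea = 101 kJ mol⁻¹, ΔH = −36.0 kJ mol⁻¹)
    partner → decomposed reagent (k = 0.100 h⁻¹, Ea = 88.0 kJ mol⁻¹)
    intermediate A → intermediate B (k = 0.378 h⁻¹, Ea = 92.0 kJ mol⁻¹)
    partner + intermediate B → target (k = 0.755 M⁻¹ h⁻¹, Ea = 65.0 kJ mol⁻¹)
    intermediate A → side product (k = 0.124 h⁻¹, Ea = 98.0 kJ mol⁻¹)
    (constants at 20 °C)

For elm, K gives 37.0% against 41.5%, and for cedar 22.7% against 25.3%; read back from cedar, K is 1.47. Cedar, where partner is the limiting reagent, shows what the consumption of partner costs: with partner held at its charge, target reaches 45.6% instead of 25.3%, the largest single effect tested there. At 6.00 h cedar holds 16.4% of its partner charge beside 41.2% of the substrate as intermediate B.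

(The numbers in the tables are calculated from invented constants; the scatter is artificial.)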